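Ring C is traced back to a 2-benzyloxy-1,3-diketone hung on C4a, and ring A is then dismantled completely by cutting C8a–C4a, C5–C6 and C8–C8a. The feature exploited is that ring A is a 1,2,3,5-tetraoxygenated benzene whose oxygens all differ: O1 on C8a, acetate on C8, methyl ether on C7, chelated hydroxyl on C5, with only C6–H and fusion carbon C4a between them. One thermal benzannulation of a cyclobutenone with an alkynyl ether delivers this ring with the oxygens already told apart (free phenol, MOM acetal, methyl, ethyl). The precursor is racemic 3-methoxy-4-(methoxymethoxy)cyclobut-2-enone, three steps from dimethyl squarate; its partner is commercial ethoxyacetylene.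

Key step: step 4

Remark: compounds 2, 4, 6, 9, 11 and 21 are racemates. All their stereocentres vanish before the achiral target, so no stereocontrol is required.

Step 1
Reactants: 1 dimethyl squarate
Product: 3 3-methoxycyclobut-3-ene-1,2-dione (methyl semisquarate), via hydroxycyclobutenone 2 (not isolated)
Conditions: LiAlH(OtBu)3, THF, −78 → −20 °C, H2O quench; crude 2, conc. HCl (cat.), CH2Cl2, rt
Reagents that add atoms: water, O
Why: Hydride 1,2-reduction of one squarate carbonyl followed by acid-catalysed allylic transposition and hemiketal collapse (the standard squarate-to-cyclobutenedione sequence): the carbinol of 2, formed as a racemate without consequence, ionises, water returns at the distal methoxy-bearing carbon and methanol is expelled, so the reduced carbon ends as the ring =CH.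

Step 2
Reactants: 3 methyl semisquarate
Product: 4 4-hydroxy-3-methoxycyclobut-2-en-1-one (racemic)
Conditions: LiAlH(OtBu)3 (1 equiv), THF, −78 °C; Na2SO4·10H2O quench, filtration
Reagents that add atoms: none
Why: Regioselective 1,2-reduction of a cyclobutenedione: the C2 carbonyl next to C–OMe is a plain ketone whereas C1 is deactivated as a vinylogous ester (MeO–C=CH–C=O), so the bulky hydride should add once and only at C2, giving a racemic carbinol whose configuration is irrelevant because this carbon becomes arene carbon C8.

Step 3
Reactants: 4 4-hydroxy-3-methoxycyclobut-2-en-1-one; 5 chloromethyl methyl ether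
Product: 6 3-methoxy-4-(methoxymethoxy)cyclobut-2-en-1-one (racemic)
Conditions: MOMCl, iPr2NEt, CH2Cl2, 0 °C → rt
Reagents that add atoms: chloromethyl methyl ether 5, COCCl
Why: O-alkylation of the alcohol (MOM acetal formation) under a mild amine base, which avoids the acid-induced transposition seen in step 1 and cannot enolise C4–H (that would give an antiaromatic cyclobutadienolate); the acetal is a donor, prevents lactonisation of the later ketene and, unlike silyl or acyl groups, cannot migrate to the neighbouring phenol oxygen.

Step 4
Reactants: 6 3-methoxy-4-(methoxymethoxy)cyclobut-2-en-1-one; 7 ethoxyacetylene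
Product: 12 5-ethoxy-3-methoxy-2-(methoxymethoxy)phenol, via vinylketene 8 (not isolated), via vinylcyclobutenone 9 (not isolated), via dienylketene 10 (not isolated), via cyclohexadienone 11 (not isolated)
Conditions: 7 (3 equiv, hexanes solution), toluene, sealed tube, 80 °C; excess 7 evaporated; toluene, 110 °C; crude stirred with K2CO3, MeOH, rt, N2
Reagents that add atoms: ethoxyacetylene 7, CCOC#C
Why: Danheiser benzannulation: conrotatory four-electron opening of the C1–C4 bond of 6, with the donor OMOM group turning outward, gives vinylketene 8, whose ketene C=C adds 7 in a [2+2] cycloaddition to 9, and 9 opens reversibly to dienylketene 10. Ring A, the only ring that persists, is closed by disrotatory six-electron electrocyclisation of 10 (bond C8–C8a), and dienone 11 then tautomerises irreversibly to phenol 12, which drains all the preceding equilibria. The closest known chemistry is this same annulation of cyclobutenones with alkoxy- and siloxyalkynes, while outward opening of 4-oxygenated cyclobutenones is the first event of squarate-based quinone and phenol syntheses, so only the substituent set is untested. No lasting stereocentre is created, since the sp3 carbons of 6, 9 and 11 all end as arene carbons. The selectivity required is regiochemical and is fixed by the polarisation of 7: its nucleophilic CH terminus bonds to the electrophilic ketene carbon (C4a–C8a) and its oxygen-bearing carbon to the ketene α-carbon (C5–C6), which places OEt meta to the new OH and leaves C4a–H as the sole position ortho to it. Excess alkyne and a first stage held below the retro-ene threshold of 7 favour capture of 8 over its dimerisation or its acylation of 12.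

Step 5
Reactants: 12 5-ethoxy-3-methoxy-2-(methoxymethoxy)phenol; 5 chloromethyl methyl ether
Product: 13 5-ethoxy-1-methoxy-2,3-bis(methoxymethoxy)benzene
Conditions: MOMCl, iPr2NEt, CH2Cl2, 0 °C → reflux
Reagents that add atoms: chloromethyl methyl ether 5, COCCl
Why: Phenol O-alkylation (MOM ether formation): the C8a hydroxyl is the only acidic site, and the new acetal serves as the directing group of step 7 and leaves together with the C8 acetal in step 8, so it costs no separate deprotection.

Step 6
Reactants: 14 benzyloxyacetyl chloride; 15 N,O-dimethylhydroxylamine hydrochloride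
Product: 16 2-(benzyloxy)-N-methoxy-N-methylacetamide
Conditions: Et3N (2.2 equiv), CH2Cl2, 0 °C → rt
Reagents that add atoms: N,O-dimethylhydroxylamine hydrochloride 15, CNOC.Cl
Why: Acyl substitution of an acid chloride by the liberated hydroxylamine (Weinreb amide formation), a routine amidation with no competing functionality.

Step 7
Reactants: 13 5-ethoxy-1-methoxy-2,3-bis(methoxymethoxy)benzene; 16 2-(benzyloxy)-N-methoxy-N-methylacetamide
Product: 18 2-(benzyloxy)-1-[6-ethoxy-4-methoxy-2,3-bis(methoxymethoxy)phenyl]ethan-1-one, via aryllithium 17 (not isolated)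
Conditions: n-BuLi, THF, 0 °C; 16, −78 → 0 °C; sat. aq. NH4Cl
Reagents that add atoms: 2-(benzyloxy)-N-methoxy-N-methylacetamide 16, CON(C)C(=O)COCc1ccccc1
Why: Directed ortho-metalation followed by Weinreb ketone synthesis: C4a–H sits between the chelating OMOM group on C8a and the 5-OEt group, whereas C6–H is flanked only by simple ethers and is screened by the methyl of the buttressed 7-OMe group, so lithiation should take place at C4a, and the chelated tetrahedral adduct of 16 releases the ketone only on quenching.

Step 8
Reactants: 18 2-(benzyloxy)-1-[6-ethoxy-4-methoxy-2,3-bis(methoxymethoxy)phenyl]ethan-1-one; 19 4-(benzyloxy)benzoyl chloride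
Product: 22 3-(benzyloxy)-2-[4-(benzyloxy)phenyl]-5-ethoxy-8-hydroxy-7-methoxy-4H-chromen-4-one, via lithium enolate 20 (not isolated), via diketone 21 (not isolated)
Conditions: LiN(SiMe3)2 (2.2 equiv), THF, −78 °C; 19, −78 → 0 °C; cold 1 M HCl work-up; crude 21, conc. HCl (cat.), MeOH–THF, 55 °C, N2
Reagents that add atoms: 4-(benzyloxy)benzoyl chloride 19, O=C(Cl)c1ccc(OCc2ccccc2)cc1
Why: Claisen-type C-acylation of a chelated lithium enolate (the second equivalent of base takes up the acidic diketone proton) followed by acid-catalysed acetal cleavage and cyclodehydration, the 1,3-diketone flavone synthesis: both MOM groups fall in the same pot, and because O5 stays ethylated only the C8a hydroxyl can add to the aroyl carbonyl, so a single chromone regioisomer can form.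

Step 9
Reactants: 22 3-(benzyloxy)-2-[4-(benzyloxy)phenyl]-5-ethoxy-8-hydroxy-7-methoxy-4H-chromen-4-one
Product: 24 3-(benzyloxy)-2-[4-(benzyloxy)phenyl]-5,8-dihydroxy-7-methoxy-4H-chromen-4-one, via quinone 23 (not isolated)
Conditions: PhI(OAc)2, MeCN–THF–H2O, 0 °C; then aq. Na2S2O4, EtOAc, rt, N2
Reagents that add atoms: water, O
Why: Oxidative dealkylation of a para-alkoxyphenol to the para-quinone by a hypervalent iodine reagent followed by dithionite reduction, the quinone–quinol route long used for 5,8-dioxygenated flavones: the free 8-OH is the only site the iodane can engage, water adds at the ethoxy-bearing para carbon C5, ethanol leaves from the hemiketal, and the benzyl ethers, the 7-methyl ether and ring C are untouched.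

Step 10
Reactants: 24 3-(benzyloxy)-2-[4-(benzyloxy)phenyl]-5,8-dihydroxy-7-methoxy-4H-chromen-4-one; 25 acetic anhydride
Product: 26 3-(benzyloxy)-2-[4-(benzyloxy)phenyl]-5-hydroxy-7-methoxy-4-oxo-4H-chromen-8-yl acetate
Conditions: Ac2O (1.05 equiv), pyridine, CH2Cl2, 0 °C → rt, Ar
Reagents that add atoms: acetic anhydride 25, CC(=O)OC(C)=O
Why: Chemoselective O-acetylation: the 5-OH is locked in a strong hydrogen bond to the C4 carbonyl and is a poor nucleophile, so one equivalent of anhydride should go to the free 8-OH, the same discrimination that underlies partial alkylation of 5,8-dihydroxyflavones.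

Step 11
Reactants: 26 3-(benzyloxy)-2-[4-(benzyloxy)phenyl]-5-hydroxy-7-methoxy-4-oxo-4H-chromen-8-yl acetate
Product: 27 pollenitin 8-acetate
Conditions: H2 (1 atm), 10% Pd/C, EtOAc–THF, rt
Reagents that add atoms: none
Why: Catalytic hydrogenolysis of the two benzyl ethers under neutral, non-nucleophilic conditions, which leaves the aryl acetate, the methyl ether and the conjugated C2=C3 bond of the flavonol untouched and allows no acetyl migration because no free hydroxyl adjoins C8.

Compound list
1 | dimethyl squarate (3,4-dimethoxycyclobut-3-ene-1,2-dione) | COC1=C(OC)C(=O)C1=O | starting material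
2 | 4-hydroxy-2,3-dimethoxycyclobut-2-en-1-one (racemic) | COC1=C(OC)C(O)C1=O | intermediate
3 | 3-methoxycyclobut-3-ene-1,2-dione (methyl semisquarate) | COC1=CC(=O)C1=O | intermediate
4 | 4-hydroxy-3-methoxycyclobut-2-en-1-one (racemic) | COC1=CC(=O)C1O | intermediate
5 | chloromethyl methyl ether | COCCl | starting material
6 | 3-methoxy-4-(methoxymethoxy)cyclobut-2-en-1-one (racemic) | COCOC1C(=O)C=C1OC | intermediate
7 | ethoxyacetylene | CCOC#C | starting material
8 | (3Z)-3-methoxy-4-(methoxymethoxy)buta-1,3-dien-1-one (vinylketene, OMOM trans to the ketenyl carbon) | O=C=C/C(OC)=C/OCOC | intermediate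
9 | 3-ethoxy-4-[(Z)-1-methoxy-2-(methoxymethoxy)ethenyl]cyclobut-2-en-1-one (racemic) | CCOC1=CC(=O)C1/C(OC)=C/OCOC | intermediate
10 | (3E,5Z)-3-ethoxy-5-methoxy-6-(methoxymethoxy)hexa-1,3,5-trien-1-one (dienylketene) | O=C=C/C(OCC)=C\C(OC)=C\OCOC | intermediate
11 | 3-ethoxy-5-methoxy-6-(methoxymethoxy)cyclohexa-2,4-dien-1-one (racemic) | CCOC1=CC(=O)C(OCOC)C(OC)=C1 | intermediate
12 | 5-ethoxy-3-methoxy-2-(methoxymethoxy)phenol | CCOc1cc(O)c(OCOC)c(OC)c1 | intermediate
13 | 5-ethoxy-1-methoxy-2,3-bis(methoxymethoxy)benzene | CCOc1cc(OCOC)c(OCOC)c(OC)c1 | intermediate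
14 | benzyloxyacetyl chloride | O=C(Cl)COCc1ccccc1 | starting material
15 | N,O-dimethylhydroxylamine hydrochloride | CNOC.Cl | starting material
16 | 2-(benzyloxy)-N-methoxy-N-methylacetamide | CON(C)C(=O)COCc1ccccc1 | intermediate
17 | [6-ethoxy-4-methoxy-2,3-bis(methoxymethoxy)phenyl]lithium | [Li]c1c(OCC)cc(OC)c(OCOC)c1OCOC | intermediate
18 | 2-(benzyloxy)-1-[6-ethoxy-4-methoxy-2,3-bis(methoxymethoxy)phenyl]ethan-1-one | CCOc1cc(OC)c(OCOC)c(OCOC)c1C(=O)COCc1ccccc1 | intermediate
19 | 4-(benzyloxy)benzoyl chloride | O=C(Cl)c1ccc(OCc2ccccc2)cc1 | starting material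
20 | lithium (Z)-2-(benzyloxy)-1-[6-ethoxy-4-methoxy-2,3-bis(methoxymethoxy)phenyl]ethen-1-olate | [Li]O/C(=C\OCc1ccccc1)c1c(OCC)cc(OC)c(OCOC)c1OCOC | intermediate
21 | 2-(benzyloxy)-1-[4-(benzyloxy)phenyl]-3-[6-ethoxy-4-methoxy-2,3-bis(methoxymethoxy)phenyl]propane-1,3-dione (racemic, enolisable) | CCOc1cc(OC)c(OCOC)c(OCOC)c1C(=O)C(OCc1ccccc1)C(=O)c1ccc(OCc2ccccc2)cc1 | intermediate
22 | 3-(benzyloxy)-2-[4-(benzyloxy)phenyl]-5-ethoxy-8-hydroxy-7-methoxy-4H-chromen-4-one | CCOc1cc(OC)c(O)c2oc(-c3ccc(OCc4ccccc4)cc3)c(OCc3ccccc3)c(=O)c12 | intermediate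
23 | 3-(benzyloxy)-2-[4-(benzyloxy)phenyl]-7-methoxy-4H-chromene-4,5,8-trione | COC1=CC(=O)C2=C(OC(c3ccc(OCc4ccccc4)cc3)=C(OCc3ccccc3)C2=O)C1=O | intermediate
24 | 3-(benzyloxy)-2-[4-(benzyloxy)phenyl]-5,8-dihydroxy-7-methoxy-4H-chromen-4-one | COc1cc(O)c2c(=O)c(OCc3ccccc3)c(-c3ccc(OCc4ccccc4)cc3)oc2c1O | intermediate
25 | acetic anhydride | CC(=O)OC(C)=O | starting material
26 | 3-(benzyloxy)-2-[4-(benzyloxy)phenyl]-5-hydroxy-7-methoxy-4-oxo-4H-chromen-8-yl acetate | COc1cc(O)c2c(=O)c(OCc3ccccc3)c(-c3ccc(OCc4ccccc4)cc3)oc2c1OC(C)=O | intermediate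
27 | pollenitin 8-acetate (3,5-dihydroxy-2-(4-hydroxyphenyl)-7-methoxy-4-oxo-4H-chromen-8-yl acetate) | COc1cc(O)c2c(=O)c(O)c(-c3ccc(O)cc3)oc2c1OC(C)=O | target

Total step count: 11. Longest linear sequence: 10 (steps 1–5 and 7–11). Step 6 is a one-step side branch.

Steps most likely to fail

Step 4.
- **What may go wrong:** The doubly donor-substituted vinylketene may reclose faster than it is captured. It may also oligomerise or acylate the product phenol. The alkynyl ether may fragment by retro-ene reaction at the temperature needed for the second ring opening.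
- **Fallback:** This is conventional arene chemistry that sets out from chloromethyl methyl ether 5 and rejoins the route at 13, bypassing 12. Purchased 5-hydroxyvanillin F1 is converted with 5 and iPr2NEt into the bis-MOM aldehyde F2. Baeyer–Villiger oxidation with mCPBA (NaHCO3 buffer) gives the aryl formate F3. Methanolysis with K2CO3 in MeOH frees the phenol F4, and O-ethylation with EtI and K2CO3 in DMF gives 13.

Step 8.
- **What may go wrong:** The hindered α-alkoxy enolate may be acylated on oxygen instead of carbon, or proton transfer from the acidic product may stall conversion.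
- **Fallback:** It sets out from 18 and returns at 21. Enolate 20 is added at −78 °C to 4-(benzyloxy)benzaldehyde in an aldol addition, where only attack through carbon gives a stable product. This gives the β-hydroxy ketone F5. Oxidation with Dess–Martin periodinane then gives diketone 21, which is cyclised as in step 8.

Step 9.
- **What may go wrong:** Water may attack at C7 rather than C5, which means ortho-quinone formation with loss of the methyl ether. The electrophilic quinone may also decay before it is reduced.
- **Fallback:** It sets out from 22 and comes back at target 27, replacing steps 9–11. Acetylation of 22 with 25, pyridine and DMAP gives the 5-O-ethyl 8-acetate F6. BCl3 with pentamethylbenzene in CH2Cl2 (−78 → 0 °C, cold aqueous quench without alcohol) then removes both benzyl ethers. Through chelation to the C4 carbonyl it also removes the peri ethyl ether.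

Further compounds
F1 | step 4 | 3,4-dihydroxy-5-methoxybenzaldehyde (5-hydroxyvanillin, purchased) | COc1cc(C=O)cc(O)c1O
F2 | step 4 | 3-methoxy-4,5-bis(methoxymethoxy)benzaldehyde | COCOc1cc(C=O)cc(OC)c1OCOC
F3 | step 4 | 3-methoxy-4,5-bis(methoxymethoxy)phenyl formate | COCOc1cc(OC=O)cc(OC)c1OCOC
F4 | step 4 | 3-methoxy-4,5-bis(methoxymethoxy)phenol | COCOc1cc(O)cc(OC)c1OCOC
F5 | step 8 | 2-(benzyloxy)-3-[4-(benzyloxy)phenyl]-1-[6-ethoxy-4-methoxy-2,3-bis(methoxymethoxy)phenyl]-3-hydroxypropan-1-one (diastereomer mixture, both centres lost on oxidation and cyclisation) | CCOc1cc(OC)c(OCOC)c(OCOC)c1C(=O)C(OCc1ccccc1)C(O)c1ccc(OCc2ccccc2)cc1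
F6 | step 9 | 3-(benzyloxy)-2-[4-(benzyloxy)phenyl]-5-ethoxy-7-methoxy-4-oxo-4H-chromen-8-yl acetate | CCOc1cc(OC)c(OC(C)=O)c2oc(-c3ccc(OCc4ccccc4)cc3)c(OCc3ccccc3)c(=O)c12
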